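## Retrosynthetic overview

- The target comes from its 5-O-MOM ether by mild acid. That ether comes from the racemic flavanone by a kinetic resolution in which asymmetric transfer hydrogenation consumes only the 2R ketone.
- Ring C is the only ring that is built, by oxa-Michael closure of a 2'-hydroxychalcone. Its single free phenol is the one next to geranyl, so closure gives the 8-geranyl and not the 6-geranyl flavanone. Rings A and B are bought as arenes.
- The key C–C bond (C2–C3 of the flavanone) is made by a Claisen–Schmidt aldol condensation of a geranylated 2-hydroxy-4-methoxy-6-(methoxymethoxy)acetophenone with benzaldehyde.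
- The acetophenone comes from 5-methoxyresorcinol by two directed ortho-metalations. Geranyl goes between OEE and OMe while OTIPS blocks the other sites. After OTIPS is exchanged for OMOM, acetyl goes between OEE and OMOM, and selective OEE removal frees the right phenol.

Assumption: geranyl = (2E)-3,7-dimethylocta-2,6-dien-1-yl and the target is the (2S)-flavanone, as the SMILES encodes; EE = 1-ethoxyethyl, whose acetal carbon is racemic in every compound that carries it and is removed in step 7.

## Route

Step 1
Reactants: 1 5-methoxyresorcinol (5-methoxybenzene-1,3-diol); 2 chlorotriisopropylsilane (TIPSCl)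
Product: 3 3-methoxy-5-(triisopropylsilyloxy)phenol
Conditions: TIPSCl (1.0 equiv), imidazole (2.0 equiv), DMF, 0 °C to rt; chromatography, bis-silyl ether and diol recycled
Reagents that add atoms: chlorotriisopropylsilane, CC(C)[Si](Cl)(C(C)C)C(C)C
Why: Statistical mono-silylation (silyl ether formation) of a symmetric diol, expected about 45–50% per pass, installs a bulky group that later shields both of its ortho positions from lithiation.

Step 2
Reactants: 3 3-methoxy-5-(triisopropylsilyloxy)phenol; 4 ethyl vinyl ether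
Product: 5 [3-(1-ethoxyethoxy)-5-methoxyphenoxy]triisopropylsilane
Conditions: ethyl vinyl ether (3 equiv), PPTS (5 mol%), CH2Cl2, rt
Reagents that add atoms: ethyl vinyl ether, C=COCC
Why: Acid-catalysed addition of the phenol to the vinyl ether (acetal formation) gives OEE, a strong ortho-director that can later be cleaved without touching a MOM ether.

Step 3
Reactants: 5 [3-(1-ethoxyethoxy)-5-methoxyphenoxy]triisopropylsilane; 6 geranyl bromide ((2E)-1-bromo-3,7-dimethylocta-2,6-diene)
Product: 9 [3-(1-ethoxyethoxy)-4-geranyl-5-methoxyphenoxy]triisopropylsilane, via aryllithium 7 (not isolated), via arylcopper 8 (not isolated)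
Conditions: n-BuLi (1.15 equiv), THF, 0 °C, 1 h; CuI (1.2 equiv), −40 °C; geranyl bromide (1.2 equiv), −40 °C to rt
Reagents that add atoms: geranyl bromide, BrC/C=C(\C)CCC=C(C)C
Why: Directed ortho-metalation takes the only ring position flanked by the coordinating OEE and OMe groups (OTIPS blocks its neighbours), and the arylcopper alkylates the allylic bromide at its primary carbon (SN2), so the E alkene is kept.

Step 4
Reactants: 9 [3-(1-ethoxyethoxy)-4-geranyl-5-methoxyphenoxy]triisopropylsilane
Product: 10 3-(1-ethoxyethoxy)-4-geranyl-5-methoxyphenol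
Conditions: TBAF (1.1 equiv), THF, 0 °C
Reagents that add atoms: none
Why: Fluoride-mediated desilylation frees the phenol while the base-stable EE acetal and the alkenes are untouched.

Step 5
Reactants: 10 3-(1-ethoxyethoxy)-4-geranyl-5-methoxyphenol; 11 chloromethyl methyl ether (MOMCl)
Product: 12 1-(1-ethoxyethoxy)-2-geranyl-3-methoxy-5-(methoxymethoxy)benzene
Conditions: MOMCl (1.5 equiv), i-Pr2NEt (2.5 equiv), CH2Cl2, 0 °C to rt
Reagents that add atoms: chloromethyl methyl ether, COCCl
Why: Williamson-type O-alkylation gives a MOM ether that is base-stable, directs the next lithiation and survives the later removal of OEE.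

Step 6
Reactants: 12 1-(1-ethoxyethoxy)-2-geranyl-3-methoxy-5-(methoxymethoxy)benzene; 13 N-methoxy-N-methylacetamide
Product: 16 1-[2-(1-ethoxyethoxy)-3-geranyl-4-methoxy-6-(methoxymethoxy)phenyl]ethan-1-one, via aryllithium 14 (not isolated), via tetrahedral lithium adduct 15 (not isolated)
Conditions: n-BuLi (1.2 equiv), THF, 0 °C, 1 h; MeC(O)N(OMe)Me (1.5 equiv), −78 to 0 °C; H2O
Reagents that add atoms: N-methoxy-N-methylacetamide, CC(=O)N(C)OC
Why: The second directed ortho-metalation goes to the carbon flanked by the two acetal-type directors OEE and OMOM, and Weinreb acylation stops at the ketone because the chelated tetrahedral adduct collapses only on work-up.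

Step 7
Reactants: 16 1-[2-(1-ethoxyethoxy)-3-geranyl-4-methoxy-6-(methoxymethoxy)phenyl]ethan-1-one
Product: 17 1-[3-geranyl-2-hydroxy-4-methoxy-6-(methoxymethoxy)phenyl]ethan-1-one
Conditions: PPTS (0.2 equiv), MeOH, rt
Reagents that add atoms: none
Why: Mild acid-catalysed transacetalisation cleaves the 1-ethoxyethyl acetal far faster than the MOM ether, leaving exactly one free phenol, the one next to geranyl.

Step 8
Reactants: 17 1-[3-geranyl-2-hydroxy-4-methoxy-6-(methoxymethoxy)phenyl]ethan-1-one; 18 benzaldehyde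
Product: 20 (2E)-1-[3-geranyl-2-hydroxy-4-methoxy-6-(methoxymethoxy)phenyl]-3-phenylprop-2-en-1-one, via aldol adduct 19 (not isolated)
Conditions: PhCHO (1.3 equiv), KOH (50% aq, excess), EtOH, rt, 24–36 h; aq NH4Cl
Reagents that add atoms: benzaldehyde, O=Cc1ccccc1
Why: Claisen–Schmidt aldol condensation joins the two fragments, since the ketone enolate adds to the non-enolisable aldehyde and E1cB loss of water gives the conjugated E enone.

Step 9
Reactants: 20 (2E)-1-[3-geranyl-2-hydroxy-4-methoxy-6-(methoxymethoxy)phenyl]-3-phenylprop-2-en-1-one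
Product: 21 racemic 8-geranyl-7-methoxy-5-(methoxymethoxy)-2-phenylchroman-4-one
Conditions: NaOAc (10 equiv), EtOH, reflux; recovered 20 recycled
Reagents that add atoms: none
Why: Base-mediated intramolecular oxa-Michael addition of the only free phenol closes ring C, which fixes geranyl at C8 and gives C2 as a racemate.

Step 10
Reactants: 21 racemic 8-geranyl-7-methoxy-5-(methoxymethoxy)-2-phenylchroman-4-one
Product: 22 (2S)-8-geranyl-7-methoxy-5-(methoxymethoxy)-2-phenylchroman-4-one
Conditions: RuCl[(R,R)-TsDPEN](p-cymene) (2 mol%), HCO2H/Et3N (5:2), EtOAc, 30 °C, stopped at about 55% conversion; chromatography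
Reagents that add atoms: none
Why: Kinetic resolution by Noyori–Ikariya asymmetric transfer hydrogenation, in which the (R,R) catalyst (4R carbinol, hydride delivered trans to the C2 phenyl) reduces the 2R ketone to the cis flavanol much faster, so the 2S ketone is recovered in high ee (at most 50% yield) and C2 is thereby fixed as S.

Step 11
Reactants: 22 (2S)-8-geranyl-7-methoxy-5-(methoxymethoxy)-2-phenylchroman-4-one
Product: 23 (2S)-8-geranyl-5-hydroxy-7-methoxy-2-phenylchroman-4-one (CNP0209584.2)
Conditions: HCl (0.5 M) in MeOH, rt to 40 °C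
Reagents that add atoms: none
Why: Acid-catalysed acetal cleavage (MOM removal, eased by the neighbouring carbonyl) is mild enough to leave the geranyl alkenes and ring C intact, so the S configuration at C2 is not scrambled.

## Compound list

1 | 5-methoxyresorcinol | COc1cc(O)cc(O)c1 | starting material
2 | chlorotriisopropylsilane | CC(C)[Si](Cl)(C(C)C)C(C)C | starting material
3 | 3-methoxy-5-(triisopropylsilyloxy)phenol | COc1cc(O)cc(O[Si](C(C)C)(C(C)C)C(C)C)c1 | intermediate
4 | ethyl vinyl ether | C=COCC | starting material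
5 | [3-(1-ethoxyethoxy)-5-methoxyphenoxy]triisopropylsilane | CCOC(C)Oc1cc(OC)cc(O[Si](C(C)C)(C(C)C)C(C)C)c1 | intermediate
6 | geranyl bromide, (2E)-1-bromo-3,7-dimethylocta-2,6-diene | BrC/C=C(\C)CCC=C(C)C | starting material
7 | aryllithium from 5, lithium on the ring carbon between OEE and OMe | [Li]c1c(OC)cc(O[Si](C(C)C)(C(C)C)C(C)C)cc1OC(C)OCC | intermediate (not isolated)
8 | arylcopper from 7, copper on the same carbon | [Cu]c1c(OC)cc(O[Si](C(C)C)(C(C)C)C(C)C)cc1OC(C)OCC | intermediate (not isolated)
9 | [3-(1-ethoxyethoxy)-4-geranyl-5-methoxyphenoxy]triisopropylsilane | CCOC(C)Oc1cc(O[Si](C(C)C)(C(C)C)C(C)C)cc(OC)c1C/C=C(\C)CCC=C(C)C | intermediate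
10 | 3-(1-ethoxyethoxy)-4-geranyl-5-methoxyphenol | CCOC(C)Oc1cc(O)cc(OC)c1C/C=C(\C)CCC=C(C)C | intermediate
11 | chloromethyl methyl ether | COCCl | starting material
12 | 1-(1-ethoxyethoxy)-2-geranyl-3-methoxy-5-(methoxymethoxy)benzene | CCOC(C)Oc1cc(OCOC)cc(OC)c1C/C=C(\C)CCC=C(C)C | intermediate
13 | N-methoxy-N-methylacetamide | CC(=O)N(C)OC | starting material
14 | aryllithium from 12, lithium on the ring carbon between OEE and OMOM | [Li]c1c(OCOC)cc(OC)c(C/C=C(\C)CCC=C(C)C)c1OC(C)OCC | intermediate (not isolated)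
15 | tetrahedral lithium adduct of 14 and 13 (lithium hemiaminal alkoxide) | CC(O[Li])(N(C)OC)c1c(OCOC)cc(OC)c(C/C=C(\C)CCC=C(C)C)c1OC(C)OCC | intermediate (not isolated)
16 | 1-[2-(1-ethoxyethoxy)-3-geranyl-4-methoxy-6-(methoxymethoxy)phenyl]ethan-1-one | CC(=O)c1c(OCOC)cc(OC)c(C/C=C(\C)CCC=C(C)C)c1OC(C)OCC | intermediate
17 | 1-[3-geranyl-2-hydroxy-4-methoxy-6-(methoxymethoxy)phenyl]ethan-1-one | CC(=O)c1c(OCOC)cc(OC)c(C/C=C(\C)CCC=C(C)C)c1O | intermediate
18 | benzaldehyde | O=Cc1ccccc1 | starting material
19 | racemic aldol adduct, 1-[3-geranyl-2-hydroxy-4-methoxy-6-(methoxymethoxy)phenyl]-3-hydroxy-3-phenylpropan-1-one | O=C(CC(O)c1ccccc1)c1c(OCOC)cc(OC)c(C/C=C(\C)CCC=C(C)C)c1O | intermediate (not isolated)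
20 | (2E)-1-[3-geranyl-2-hydroxy-4-methoxy-6-(methoxymethoxy)phenyl]-3-phenylprop-2-en-1-one | O=C(/C=C/c1ccccc1)c1c(OCOC)cc(OC)c(C/C=C(\C)CCC=C(C)C)c1O | intermediate
21 | racemic 8-geranyl-7-methoxy-5-(methoxymethoxy)-2-phenylchroman-4-one | COc1cc(OCOC)c2c(c1C/C=C(\C)CCC=C(C)C)OC(c1ccccc1)CC2=O | intermediate
22 | (2S)-8-geranyl-7-methoxy-5-(methoxymethoxy)-2-phenylchroman-4-one | COc1cc(OCOC)c2c(c1C/C=C(\C)CCC=C(C)C)O[C@H](c1ccccc1)CC2=O | intermediate
23 | (2S)-8-geranyl-5-hydroxy-7-methoxy-2-phenylchroman-4-one | COc1cc(O)c2c(c1C/C=C(\C)CCC=C(C)C)O[C@H](c1ccccc1)CC2=O | target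

## Step count and risks

Total steps: 11. Longest linear sequence: 11 (from 1; all other inputs are purchased).

**Risk 1, step 3.** The arylcopper may react sluggishly or give some branched (SN2') product. The fallback sets out from 5 and comes back at 9. Compound 5 is lithiated as before (aryllithium 7) and trapped with 2-isopropoxy-4,4,5,5-tetramethyl-1,3,2-dioxaborolane to give 2-[2-(1-ethoxyethoxy)-6-methoxy-4-(triisopropylsilyloxy)phenyl]-4,4,5,5-tetramethyl-1,3,2-dioxaborolane F1. F1 is then coupled with geranyl bromide 6 using Pd(PPh3)4 and K2CO3 in THF/H2O. This is a Suzuki–Miyaura-type allyl–aryl coupling through a π-allyl complex that is attacked at its less hindered end, and it gives 9.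

**Risk 2, step 6.** n-BuLi may deprotonate the benzylic and allylic CH2 of geranyl, or the hindered aryllithium may acylate poorly. The fallback sets out from 12 and comes back at 17, and it uses no strong base. PPTS in MeOH removes the EE group to give 2-geranyl-3-methoxy-5-(methoxymethoxy)phenol F2. MgCl2, Et3N and paraformaldehyde in MeCN at reflux then formylate the only free ortho position of the phenol to give 3-geranyl-2-hydroxy-4-methoxy-6-(methoxymethoxy)benzaldehyde F3. MeMgBr adds to the aldehyde to give racemic 2-geranyl-6-(1-hydroxyethyl)-3-methoxy-5-(methoxymethoxy)phenol F4, and MnO2 in CH2Cl2 oxidises the benzylic alcohol to 17.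

**Risk 3, step 10.** The carbonyl flanked by the 5-OMOM group may be reduced too slowly or with too low a selectivity factor. The fallback sets out from 21 and comes back at 22. Racemic 21 is separated by preparative HPLC on a cellulose tris(3,5-dimethylphenylcarbamate) phase into 22 and its mirror image (2R)-8-geranyl-7-methoxy-5-(methoxymethoxy)-2-phenylchroman-4-one F5. F5 is racemised back to 21 through chalcone 20 with NaOAc in refluxing EtOH and resubmitted.

Further compounds
F1 | step 3 | 2-[2-(1-ethoxyethoxy)-6-methoxy-4-(triisopropylsilyloxy)phenyl]-4,4,5,5-tetramethyl-1,3,2-dioxaborolane | CCOC(C)Oc1cc(O[Si](C(C)C)(C(C)C)C(C)C)cc(OC)c1B1OC(C)(C)C(C)(C)O1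
F2 | step 6 | 2-geranyl-3-methoxy-5-(methoxymethoxy)phenol | COCOc1cc(O)c(C/C=C(\C)CCC=C(C)C)c(OC)c1
F3 | step 6 | 3-geranyl-2-hydroxy-4-methoxy-6-(methoxymethoxy)benzaldehyde | O=Cc1c(O)c(C/C=C(\C)CCC=C(C)C)c(OC)cc1OCOC
F4 | step 6 | racemic 2-geranyl-6-(1-hydroxyethyl)-3-methoxy-5-(methoxymethoxy)phenol | CC(O)c1c(O)c(C/C=C(\C)CCC=C(C)C)c(OC)cc1OCOC
F5 | step 10 | (2R)-8-geranyl-7-methoxy-5-(methoxymethoxy)-2-phenylchroman-4-one | COc1cc(OCOC)c2c(c1C/C=C(\C)CCC=C(C)C)O[C@@H](c1ccccc1)CC2=O
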